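**Plan**
- Retrosynthesis: the lactone C2(=O)–C3 bond and the bond from the C3–CH2 group to C5 of the dihydrobenzofuran are cut in one operation, giving aryl bromide 9 and homoallylic alcohol 23. This works because the lactone carbonyl sits on a ring oxygen bound to a primary CH2 (lactone C5), so it can be an alkoxycarbonyl radical from an oxalate half-ester, and because C3 carries an exocyclic CH2–aryl, so C3 and that CH2 can be a vinyl group on C4.
- 23 is cut at the ArCH2–C bond (enolate alkylation with benzyl bromide 18); 18 is cut at the C1–C2 bond of the arylglycerol unit (aldol) and at the ArO–CH2 bond; 9 is cut at the C2–C3 bond of the dihydrobenzofuran (carbene C–H insertion).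
- Forward: the dihydrobenzofuran ring is made first in one fragment; the arylglycerol aryl ether chain and then the vinyl-bearing centre are built in the other; the lactone ring closes last, in the step that joins the fragments; two deprotections follow.
- Stereochemistry: dihydrobenzofuran C2 from the chiral dirhodium catalyst and C3 by epimerisation to trans; the erythro (1R,2S) arylglycerol pair from an Evans syn-aldol followed by Mitsunobu inversion at the carbinol; lactone C4 from an Evans deconjugative alkylation; lactone C3 from the trans-selective 5-exo cyclization controlled by C4.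

Key step: step 17

Assumption: Rh2(R-PTTL)4, dirhodium tetrakis[N-phthaloyl-(R)-tert-leucinate], is taken to deliver the (2S)-dihydrobenzofuran in step 4; if the sense is the opposite, Rh2(S-PTTL)4 is used with no other change.

**Route**

Step 1
Reactants: 1 4-bromo-2-methoxyphenol
Product: 2 4-bromo-2-iodo-6-methoxyphenol
Conditions: NIS, MeCN, rt
Reagents that add atoms: N-iodosuccinimide, O=C1CCC(=O)N1I
Why: Electrophilic aromatic iodination should go ortho to the phenolic oxygen because the para position carries bromine, as in the iodination of vanillin.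

Step 2
Reactants: 2 4-bromo-2-iodo-6-methoxyphenol; 3 [4-(benzyloxy)-3-methoxyphenyl]methanol
Product: 4 aryl benzyl ether
Conditions: PPh3, DIAD, THF, 0 °C to rt
Reagents that add atoms: none
Why: Mitsunobu etherification of an acidic phenol with a primary benzylic alcohol, with no stereocentre involved.

Step 3
Reactants: 4 aryl benzyl ether; 5 ethyl diazoacetate
Product: 6 aryl diazoacetate
Conditions: Pd(PPh3)4 (5 mol %), Ag2CO3, Et3N, toluene, rt
Reagents that add atoms: none
Why: Pd(PPh3)4-catalysed cross-coupling of an aryl iodide with the C–H bond of a diazoacetate keeps the diazo group and should occur only at the C–I bond, the C–Br bond being inert to zerovalent palladium at room temperature.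

Step 4
Reactants: 6 aryl diazoacetate
Product: 7 cis-dihydrobenzofuran ester (2S,3R)
Conditions: Rh2(R-PTTL)4 (1 mol %), toluene, −60 °C
Reagents that add atoms: none
Why: Enantioselective intramolecular 1,5 C–H insertion of the aryl(ester) rhodium carbene into the benzylic O–CH2 group forms the C2–C3 bond and should give the cis-dihydrobenzofuran, with C2 set by the chiral carboxylate ligands.

Step 5
Reactants: 7 cis-dihydrobenzofuran ester
Product: 8 trans-dihydrobenzofuran ester (2S,3S)
Conditions: NaOEt (0.2 equiv), EtOH/THF, rt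
Reagents that add atoms: none
Why: Base-mediated epimerisation of the ester-bearing C3 through its enolate should give the more stable trans isomer under thermodynamic control while C2 is untouched.

Step 6
Reactants: 8 trans-dihydrobenzofuran ester
Product: 9 aryl bromide alcohol (2S,3R)
Conditions: LiBH4, THF, 0 °C to rt
Reagents that add atoms: none
Why: Hydride reduction of the ester to the primary alcohol leaves the aryl bromide and benzyl ether intact and changes no stereocentre.

Step 7
Reactants: 10 methyl 4-hydroxy-3-methoxybenzoate; 11 (4R)-4-benzyl-3-(chloroacetyl)-1,3-oxazolidin-2-one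
Product: 12 aryloxyacetyl imide
Conditions: K2CO3, KI (cat.), MeCN, rt
Reagents that add atoms: none
Why: Williamson ether synthesis by SN2 displacement of the activated α-chloride by the phenoxide, which should be faster than attack at the imide carbonyl.

Step 8
Reactants: 12 aryloxyacetyl imide; 13 4-(benzyloxy)-3-methoxybenzaldehyde
Product: 14 syn-aldol adduct (2R,3S)
Conditions: Bu2BOTf, iPr2NEt, CH2Cl2, −78 to 0 °C; then 13, −78 to 0 °C; pH 7 buffer, MeOH, H2O2
Reagents that add atoms: none
Why: Evans syn-aldol reaction through the Z boron enolate and a Zimmerman–Traxler chair, in which the (R)-auxiliary should set the aryloxy-bearing carbon as R and the carbinol carbon as S.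

Step 9
Reactants: 14 syn-aldol adduct
Product: 15 inverted benzoate (2R,3R)
Conditions: PhCO2H, PPh3, DIAD, THF, 0 °C to rt
Reagents that add atoms: benzoic acid, OC(=O)c1ccccc1
Why: Mitsunobu esterification with SN2 inversion at the benzylic carbinol carbon should turn the syn adduct into the anti (erythro) series, elimination being disfavoured because allylic strain holds the imide α-hydrogen in the carbonyl plane.

Step 10
Reactants: 15 inverted benzoate
Product: 16 erythro triol (1R,2S)
Conditions: LiAlH4, THF, 0 °C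
Reagents that add atoms: none
Why: Hydride reduction should cleave the auxiliary to the primary alcohol, remove the benzoate and reduce the aryl methyl ester to the benzylic alcohol in one operation without touching either stereocentre.

Step 11
Reactants: 16 erythro triol
Product: 17 acetonide benzylic alcohol
Conditions: 2,2-dimethoxypropane, PPTS (cat.), acetone, rt; then MeOH
Reagents that add atoms: 2,2-dimethoxypropane, COC(C)(C)OC
Why: Ketalisation of the 1,3-diol should give the trans-4,5-disubstituted 1,3-dioxane with both substituents equatorial, and the lone benzylic alcohol cannot form a cyclic ketal.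

Step 12
Reactants: 17 acetonide benzylic alcohol
Product: 18 acetonide benzyl bromide
Conditions: CBr4, PPh3, CH2Cl2, 0 °C
Reagents that add atoms: carbon tetrabromide, BrC(Br)(Br)Br
Why: Appel bromination of the primary benzylic alcohol runs under neutral conditions that leave the acetonide intact.

Step 13
Reactants: 19 (4R)-4-benzyl-1,3-oxazolidin-2-one; 20 (E)-but-2-enoyl chloride
Product: 21 N-crotonyl oxazolidinone
Conditions: n-BuLi, THF, −78 °C; then 20
Reagents that add atoms: none
Why: N-acylation of the lithiated oxazolidinone with the acid chloride.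

Step 14
Reactants: 21 N-crotonyl oxazolidinone; 18 acetonide benzyl bromide
Product: 22 α-benzylated but-3-enoyl imide (2R)
Conditions: NaHMDS, THF, −78 °C; then 18, −78 to −40 °C
Reagents that add atoms: none
Why: Evans deconjugative alkylation, in which γ-deprotonation gives the chelated Z sodium dienolate that should be benzylated at the α-carbon on the face opposite the auxiliary benzyl group, so that the (R)-auxiliary gives the (R)-configured vinyl-bearing centre.

Step 15
Reactants: 22 α-benzylated but-3-enoyl imide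
Product: 23 homoallylic alcohol (2R)
Conditions: LiBH4, MeOH (1 equiv), THF, 0 °C
Reagents that add atoms: none
Why: Reductive cleavage of the N-acyl oxazolidinone should give the primary alcohol without epimerisation or alkene migration.

Step 16
Reactants: 23 homoallylic alcohol
Product: 25 cesium oxalate half-ester, via chlorooxoacetate ester 24 (not isolated)
Conditions: (COCl)2, 2,6-lutidine, CH2Cl2, 0 °C; concentrate; CsHCO3, THF/H2O, 0 °C
Reagents that add atoms: oxalyl chloride, O=C(Cl)C(Cl)=O; water, O; cesium hydrogen carbonate, [Cs+].OC([O-])=O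
Why: Acylation of the primary alcohol by excess oxalyl chloride and buffered hydrolysis of the remaining acid chloride should give the oxalate half-ester as its cesium salt, the lutidine and hydrogen carbonate keeping the acetonide away from acid.

Step 17
Reactants: 25 cesium oxalate half-ester; 9 aryl bromide alcohol
Product: 26 protected lactone (3R,4R)
Conditions: Ir[dF(CF3)ppy]2(dtbbpy)PF6 (2 mol %), NiBr2(dme) (10 mol %), 4,4'-di-tert-butyl-2,2'-bipyridine (15 mol %), DME/DMF 3:1, H2O (10 equiv), 450 nm LEDs, 60 °C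
Reagents that add atoms: none
Why: Excited Ir[dF(CF3)ppy]2(dtbbpy)PF6 oxidises the oxalate carboxylate of 25, loss of CO2 gives a primary alkoxycarbonyl radical that does not lose the second CO2, this adds to the vinyl group to form the lactone C(=O)–Cα bond, and the resulting primary alkyl radical is captured by the (dtbbpy)Ni(aryl)Br complex formed from 9 and zerovalent nickel, reductive elimination from trivalent nickel giving the CH2–aryl bond. The closest known reaction type is the alkoxycarbonyl radical cyclization–cross-coupling cascade of homoallylic cesium oxalates with aryl halides under nickel/photoredox dual catalysis. The oxolan-2-one ring closes in the 5-exo-trig mode, 6-endo attack on the terminal CH2 being slower. The new α-stereocentre is controlled by the β-stereocentre: in the chair-like Beckwith–Houk transition state the allylic CH2Ar group sits pseudo-equatorial, which should give the trans-(3R,4R) lactone, and any cis isomer can be converged with DBU because trans is the more stable. The step needs cyclization to outrun direct capture of the alkoxycarbonyl radical by nickel (which would give an aryl ester) and needs carboxylate oxidation to win over oxidation of the electron-rich arenes; the first is favoured by the unhindered intramolecular vinyl acceptor and low nickel loading, the second by the irreversible decarboxylation, by the non-conjugated alkene and by keeping both phenols as benzyl ethers.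

Step 18
Reactants: 26 protected lactone
Product: 27 lactone diol with two benzyl ethers
Conditions: AcOH/THF/H2O 3:1:1, 40 °C
Reagents that add atoms: none
Why: Mild acid hydrolysis of the isopropylidene ketal, done while the phenols are still benzylated so that the benzylic alcohol is not ionised towards a quinone methide.

Step 19
Reactants: 27 lactone diol with two benzyl ethers
Product: 28 target
Conditions: H2 (1 atm), 10% Pd/C, EtOAc/MeOH, rt
Reagents that add atoms: none
Why: Hydrogenolysis under neutral conditions should cleave the two aryl benzyl ethers faster than the benzylic C–O bonds of the dihydrobenzofuran and of the secondary alcohol.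

**Compound list**

1 | 4-bromo-2-methoxyphenol | COc1cc(Br)ccc1O | starting material
2 | 4-bromo-2-iodo-6-methoxyphenol | COc1cc(Br)cc(I)c1O | intermediate
3 | [4-(benzyloxy)-3-methoxyphenyl]methanol | COc1cc(CO)ccc1OCc1ccccc1 | starting material
4 | 1-(benzyloxy)-4-[(4-bromo-2-iodo-6-methoxyphenoxy)methyl]-2-methoxybenzene | COc1cc(COc2c(I)cc(Br)cc2OC)ccc1OCc1ccccc1 | intermediate
5 | ethyl diazoacetate | CCOC(=O)C=[N+]=[N-] | starting material
6 | ethyl 2-(2-{[4-(benzyloxy)-3-methoxyphenyl]methoxy}-5-bromo-3-methoxyphenyl)-2-diazoacetate | CCOC(=O)C(=[N+]=[N-])c1cc(Br)cc(OC)c1OCc1ccc(OCc2ccccc2)c(OC)c1 | intermediate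
7 | ethyl (2S,3R)-2-[4-(benzyloxy)-3-methoxyphenyl]-5-bromo-7-methoxy-2,3-dihydro-1-benzofuran-3-carboxylate (cis) | Brc1cc(OC)c2c(c1)[C@@H](C(=O)OCC)[C@@H](c1ccc(OCc3ccccc3)c(OC)c1)O2 | intermediate
8 | ethyl (2S,3S)-2-[4-(benzyloxy)-3-methoxyphenyl]-5-bromo-7-methoxy-2,3-dihydro-1-benzofuran-3-carboxylate (trans) | Brc1cc(OC)c2c(c1)[C@H](C(=O)OCC)[C@@H](c1ccc(OCc3ccccc3)c(OC)c1)O2 | intermediate
9 | [(2S,3R)-2-[4-(benzyloxy)-3-methoxyphenyl]-5-bromo-7-methoxy-2,3-dihydro-1-benzofuran-3-yl]methanol | Brc1cc(OC)c2c(c1)[C@H](CO)[C@@H](c1ccc(OCc3ccccc3)c(OC)c1)O2 | intermediate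
10 | methyl 4-hydroxy-3-methoxybenzoate | COC(=O)c1ccc(O)c(OC)c1 | starting material
11 | (4R)-4-benzyl-3-(chloroacetyl)-1,3-oxazolidin-2-one | ClCC(=O)N1[C@H](Cc2ccccc2)COC1=O | starting material
12 | methyl 4-{2-[(4R)-4-benzyl-2-oxo-1,3-oxazolidin-3-yl]-2-oxoethoxy}-3-methoxybenzoate | COC(=O)c1ccc(OCC(=O)N2[C@H](Cc3ccccc3)COC2=O)c(OC)c1 | intermediate
13 | 4-(benzyloxy)-3-methoxybenzaldehyde | COc1cc(C=O)ccc1OCc1ccccc1 | starting material
14 | (4R)-4-benzyl-3-[(2R,3S)-3-[4-(benzyloxy)-3-methoxyphenyl]-3-hydroxy-2-[2-methoxy-4-(methoxycarbonyl)phenoxy]propanoyl]-1,3-oxazolidin-2-one | COc1cc([C@H](O)[C@H](C(=O)N3[C@H](Cc4ccccc4)COC3=O)Oc5ccc(C(=O)OC)cc5OC)ccc1OCc1ccccc1 | intermediate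
15 | (4R)-4-benzyl-3-[(2R,3R)-3-(benzoyloxy)-3-[4-(benzyloxy)-3-methoxyphenyl]-2-[2-methoxy-4-(methoxycarbonyl)phenoxy]propanoyl]-1,3-oxazolidin-2-one | COc1cc([C@@H](OC(=O)c2ccccc2)[C@H](C(=O)N3[C@H](Cc4ccccc4)COC3=O)Oc5ccc(C(=O)OC)cc5OC)ccc1OCc1ccccc1 | intermediate
16 | (1R,2S)-1-[4-(benzyloxy)-3-methoxyphenyl]-2-[4-(hydroxymethyl)-2-methoxyphenoxy]propane-1,3-diol | COc1cc([C@@H](O)[C@H](CO)Oc2ccc(CO)cc2OC)ccc1OCc1ccccc1 | intermediate
17 | [4-({(4R,5S)-4-[4-(benzyloxy)-3-methoxyphenyl]-2,2-dimethyl-1,3-dioxan-5-yl}oxy)-3-methoxyphenyl]methanol | COc1cc([C@H]2OC(C)(C)OC[C@@H]2Oc3ccc(CO)cc3OC)ccc1OCc1ccccc1 | intermediate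
18 | (4R,5S)-4-[4-(benzyloxy)-3-methoxyphenyl]-5-[4-(bromomethyl)-2-methoxyphenoxy]-2,2-dimethyl-1,3-dioxane | COc1cc([C@H]2OC(C)(C)OC[C@@H]2Oc3ccc(CBr)cc3OC)ccc1OCc1ccccc1 | intermediate
19 | (4R)-4-benzyl-1,3-oxazolidin-2-one | O=C1N[C@H](Cc2ccccc2)CO1 | starting material
20 | (E)-but-2-enoyl chloride | C/C=C/C(Cl)=O | starting material
21 | (4R)-4-benzyl-3-[(2E)-but-2-enoyl]-1,3-oxazolidin-2-one | C/C=C/C(=O)N1[C@H](Cc2ccccc2)COC1=O | intermediate
22 | (4R)-4-benzyl-3-[(2R)-2-{[4-({(4R,5S)-4-[4-(benzyloxy)-3-methoxyphenyl]-2,2-dimethyl-1,3-dioxan-5-yl}oxy)-3-methoxyphenyl]methyl}but-3-enoyl]-1,3-oxazolidin-2-one | COc1cc([C@H]2OC(C)(C)OC[C@@H]2Oc3ccc(C[C@H](C=C)C(=O)N4[C@H](Cc5ccccc5)COC4=O)cc3OC)ccc1OCc1ccccc1 | intermediate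
23 | (2R)-2-{[4-({(4R,5S)-4-[4-(benzyloxy)-3-methoxyphenyl]-2,2-dimethyl-1,3-dioxan-5-yl}oxy)-3-methoxyphenyl]methyl}but-3-en-1-ol | COc1cc([C@H]2OC(C)(C)OC[C@@H]2Oc3ccc(C[C@H](C=C)CO)cc3OC)ccc1OCc1ccccc1 | intermediate
24 | (2R)-2-{[4-({(4R,5S)-4-[4-(benzyloxy)-3-methoxyphenyl]-2,2-dimethyl-1,3-dioxan-5-yl}oxy)-3-methoxyphenyl]methyl}but-3-en-1-yl 2-chloro-2-oxoacetate | COc1cc([C@H]2OC(C)(C)OC[C@@H]2Oc3ccc(C[C@H](C=C)COC(=O)C(Cl)=O)cc3OC)ccc1OCc1ccccc1 | intermediate
25 | cesium 2-{[(2R)-2-{[4-({(4R,5S)-4-[4-(benzyloxy)-3-methoxyphenyl]-2,2-dimethyl-1,3-dioxan-5-yl}oxy)-3-methoxyphenyl]methyl}but-3-en-1-yl]oxy}-2-oxoacetate | COc1cc([C@H]2OC(C)(C)OC[C@@H]2Oc3ccc(C[C@H](C=C)COC(=O)C(=O)[O-])cc3OC)ccc1OCc1ccccc1.[Cs+] | intermediate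
26 | (3R,4R)-4-{[4-({(4R,5S)-4-[4-(benzyloxy)-3-methoxyphenyl]-2,2-dimethyl-1,3-dioxan-5-yl}oxy)-3-methoxyphenyl]methyl}-3-{[(2S,3R)-2-[4-(benzyloxy)-3-methoxyphenyl]-3-(hydroxymethyl)-7-methoxy-2,3-dihydro-1-benzofuran-5-yl]methyl}oxolan-2-one | COc1cc([C@H]2OC(C)(C)OC[C@@H]2Oc3ccc(C[C@H]4COC(=O)[C@@H]4Cc5cc(OC)c6c(c5)[C@H](CO)[C@@H](c7ccc(OCc8ccccc8)c(OC)c7)O6)cc3OC)ccc1OCc1ccccc1 | intermediate
27 | (3R,4R)-3-{[(2S,3R)-2-[4-(benzyloxy)-3-methoxyphenyl]-3-(hydroxymethyl)-7-methoxy-2,3-dihydro-1-benzofuran-5-yl]methyl}-4-[(4-{[(1R,2S)-1-[4-(benzyloxy)-3-methoxyphenyl]-1,3-dihydroxypropan-2-yl]oxy}-3-methoxyphenyl)methyl]oxolan-2-one | COc1cc([C@@H](O)[C@H](CO)Oc2ccc(C[C@H]3COC(=O)[C@@H]3Cc4cc(OC)c5c(c4)[C@H](CO)[C@@H](c6ccc(OCc7ccccc7)c(OC)c6)O5)cc2OC)ccc1OCc1ccccc1 | intermediate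
28 | (3R,4R)-3-{[(2S,3R)-2-(4-hydroxy-3-methoxyphenyl)-3-(hydroxymethyl)-7-methoxy-2,3-dihydro-1-benzofuran-5-yl]methyl}-4-[(4-{[(1R,2S)-1,3-dihydroxy-1-(4-hydroxy-3-methoxyphenyl)propan-2-yl]oxy}-3-methoxyphenyl)methyl]oxolan-2-one | COc1cc([C@@H](O)[C@H](CO)Oc2ccc(C[C@H]3COC(=O)[C@@H]3Cc3cc(OC)c4c(c3)[C@H](CO)[C@@H](c3ccc(O)c(OC)c3)O4)cc2OC)ccc1O | target

**Count and risks**

Total steps: 19. Longest linear sequence: 12 steps (steps 7–12 and 14–19).

Step 17 is the most likely to fail. The alkoxycarbonyl radical may be captured by the nickel–aryl species before it cyclizes, oxidative addition of the electron-rich aryl bromide may be slow, and the trans selectivity of ring closure may be modest. The fallback sets out from 9 and 23 and makes the same lactone bond by a tin-mediated radical cyclization onto a styrene. Alcohol 9 is silylated (TESCl, imidazole, CH2Cl2) to the triethylsilyl ether F1. A Heck reaction of F1 with the terminal alkene of 23 (Pd(OAc)2, P(o-tol)3, NaHCO3, DMF, 90 °C) gives the E-styrene homoallylic alcohol F2. Acylation with PhSeC(O)Cl and pyridine gives the Se-phenyl selenocarbonate F3. Bu3SnH and AIBN in benzene at 80 °C then generate the alkoxycarbonyl radical, which closes 5-exo onto the styrene, and the benzylic radical is reduced by the stannane to the silylated lactone F4. AcOH/THF/H2O removes the silyl ether together with the acetonide, and the route is rejoined at 27.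

Step 9 is the second. The electron-rich benzylic oxyphosphonium ion may ionise, so that inversion is incomplete, or may eliminate. The fallback sets out from 14 and replaces substitution by an oxidation–reduction pair. NaBH4 in THF/H2O removes the auxiliary to give the threo diol ester F5. DDQ in dioxane oxidises only the 4-alkoxybenzylic alcohol to the aryl ketone F6. NaBH4 in MeOH at 0 °C, which in 2-aryloxy-3-hydroxy-1-arylpropan-1-ones favours the erythro alcohol, gives the erythro diol ester F7 after separation from its epimer. LiAlH4 then reduces the aryl ester, and the route is rejoined at 16.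

Step 4 is the third. Enantiofacial control in the C–H insertion may be insufficient, or the carbene may be diverted to an oxonium ylide and rearrange. The fallback sets out from 6 and replaces asymmetric catalysis by resolution. Rh2(OAc)4 in CH2Cl2 gives the racemic cis ester F8, NaOEt in EtOH gives the racemic trans ester F9, and LiBH4 gives the racemic trans alcohol F10. Preparative chromatography on a chiral stationary phase separates the (2S,3R) enantiomer, and the route is rejoined at 9.

Further compounds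
F1 | step 17 | {[(2S,3R)-2-[4-(benzyloxy)-3-methoxyphenyl]-5-bromo-7-methoxy-2,3-dihydro-1-benzofuran-3-yl]methoxy}(triethyl)silane | Brc1cc(OC)c2c(c1)[C@H](CO[Si](CC)(CC)CC)[C@@H](c1ccc(OCc3ccccc3)c(OC)c1)O2
F2 | step 17 | (2R,3E)-4-[(2S,3R)-2-[4-(benzyloxy)-3-methoxyphenyl]-7-methoxy-3-{[(triethylsilyl)oxy]methyl}-2,3-dihydro-1-benzofuran-5-yl]-2-{[4-({(4R,5S)-4-[4-(benzyloxy)-3-methoxyphenyl]-2,2-dimethyl-1,3-dioxan-5-yl}oxy)-3-methoxyphenyl]methyl}but-3-en-1-ol | COc1cc([C@H]2OC(C)(C)OC[C@@H]2Oc3ccc(C[C@H](/C=C/c4cc(OC)c5c(c4)[C@H](CO[Si](CC)(CC)CC)[C@@H](c6ccc(OCc7ccccc7)c(OC)c6)O5)CO)cc3OC)ccc1OCc1ccccc1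
F3 | step 17 | O-[(2R,3E)-4-aryl-2-(arylmethyl)but-3-en-1-yl] Se-phenyl carbonoselenoate derived from F2 | COc1cc([C@H]2OC(C)(C)OC[C@@H]2Oc3ccc(C[C@H](/C=C/c4cc(OC)c5c(c4)[C@H](CO[Si](CC)(CC)CC)[C@@H](c6ccc(OCc7ccccc7)c(OC)c6)O5)COC(=O)[Se]c8ccccc8)cc3OC)ccc1OCc1ccccc1
F4 | step 17 | triethylsilyl ether of 26 at the dihydrobenzofuran CH2OH, (3R,4R)-lactone | COc1cc([C@H]2OC(C)(C)OC[C@@H]2Oc3ccc(C[C@H]4COC(=O)[C@@H]4Cc5cc(OC)c6c(c5)[C@H](CO[Si](CC)(CC)CC)[C@@H](c7ccc(OCc8ccccc8)c(OC)c7)O6)cc3OC)ccc1OCc1ccccc1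
F5 | step 9 | methyl 4-{[(1S,2S)-1-[4-(benzyloxy)-3-methoxyphenyl]-1,3-dihydroxypropan-2-yl]oxy}-3-methoxybenzoate | COc1cc([C@H](O)[C@H](CO)Oc2ccc(C(=O)OC)cc2OC)ccc1OCc1ccccc1
F6 | step 9 | methyl 4-{[(2S)-1-[4-(benzyloxy)-3-methoxyphenyl]-3-hydroxy-1-oxopropan-2-yl]oxy}-3-methoxybenzoate | COc1cc(C(=O)[C@H](CO)Oc2ccc(C(=O)OC)cc2OC)ccc1OCc1ccccc1
F7 | step 9 | methyl 4-{[(1R,2S)-1-[4-(benzyloxy)-3-methoxyphenyl]-1,3-dihydroxypropan-2-yl]oxy}-3-methoxybenzoate | COc1cc([C@@H](O)[C@H](CO)Oc2ccc(C(=O)OC)cc2OC)ccc1OCc1ccccc1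
F8 | step 4 | racemic cis ethyl 2-[4-(benzyloxy)-3-methoxyphenyl]-5-bromo-7-methoxy-2,3-dihydro-1-benzofuran-3-carboxylate (both enantiomers) | Brc1cc(OC)c2c(c1)[C@@H](C(=O)OCC)[C@@H](c1ccc(OCc3ccccc3)c(OC)c1)O2.Brc1cc(OC)c2c(c1)[C@H](C(=O)OCC)[C@H](c1ccc(OCc3ccccc3)c(OC)c1)O2
F9 | step 4 | racemic trans ethyl 2-[4-(benzyloxy)-3-methoxyphenyl]-5-bromo-7-methoxy-2,3-dihydro-1-benzofuran-3-carboxylate (both enantiomers) | Brc1cc(OC)c2c(c1)[C@H](C(=O)OCC)[C@@H](c1ccc(OCc3ccccc3)c(OC)c1)O2.Brc1cc(OC)c2c(c1)[C@@H](C(=O)OCC)[C@H](c1ccc(OCc3ccccc3)c(OC)c1)O2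
F10 | step 4 | racemic trans [2-[4-(benzyloxy)-3-methoxyphenyl]-5-bromo-7-methoxy-2,3-dihydro-1-benzofuran-3-yl]methanol (both enantiomers) | Brc1cc(OC)c2c(c1)[C@H](CO)[C@@H](c1ccc(OCc3ccccc3)c(OC)c1)O2.Brc1cc(OC)c2c(c1)[C@@H](CO)[C@H](c1ccc(OCc3ccccc3)c(OC)c1)O2
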